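**Strategy.** Everything rests on reading the oxolane ring (O–CH2–CH, the O–C(CH3) carbon next to the bridging ketone, and the tertiary carbinol carbon) as the adduct of an acyl-stabilised carbonyl ylide, CH2=O(+)–C(−)(CH3)–C=O, with an enol double bond. The key step is a Lewis-acid-triggered formal (3+2) cycloaddition that joins the ether CH2 to the ring CH and the O–C(CH3) carbon to the carbinol carbon, closing the oxolane and the bicyclo[2.2.2]octane at once. Its precursor is monocyclic: a dimedone-derived 1,3-bis(silyloxy)cyclohexadiene whose enantioenriched quaternary carbon carries the MOM-protected lactoyl side chain as its enol silane. The (S)-2-phenyldihydropyranone is annulated last.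

Key step: step 11

Assumption: the (S)-PHOX ligand is taken to give the (R)-quaternary carbon in step 4 by analogy with the sense known for 2-methylcyclohexanone-type enol carbonates; its enantiomer is used should the sense prove opposite.

Cage compounds are named as 4-oxatricyclo[4.3.1.0(3,7)]decanes: C1 methyl-bearing bridgehead, C2 bridging ketone, C3 O–C(CH3), O4, C5 ether CH2, C6 ring CH, C7 oxygenated bridgehead, C8/C9 the two-carbon bridge, C10 CMe2.

Step 1
Reactants: 1 dimedone (5,5-dimethylcyclohexane-1,3-dione)
Product: 2 3-isobutoxy-5,5-dimethylcyclohex-2-en-1-one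
Conditions: i-BuOH, TsOH·H2O (cat.), toluene, reflux, azeotropic removal of water
Reagents that add atoms: isobutanol (2-methylpropan-1-ol), CC(C)CO
Why: Acid-catalysed condensation of the enolised 1,3-dione with the alcohol (vinylogous esterification), driven by removal of water, masks one carbonyl so that a single regiodefined enolate can be formed next; no stereocentre.

Step 2
Reactants: 2 3-isobutoxy-5,5-dimethylcyclohex-2-en-1-one
Product: 4 rac-3-isobutoxy-5,5,6-trimethylcyclohex-2-en-1-one, via lithium dienolate 3 (not isolated)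
Conditions: LiN(i-Pr)2, THF, −78 °C; MeI, −78 → 0 °C
Reagents that add atoms: iodomethane, CI
Why: Kinetic deprotonation of a vinylogous ester occurs at the alpha' carbon (Stork–Danheiser-type enolate) and the cross-conjugated dienolate is C-methylated there; the new stereocentre is racemic and is planarised again in step 3.

Step 3
Reactants: 4 rac-3-isobutoxy-5,5,6-trimethylcyclohex-2-en-1-one
Product: 6 allyl (5-isobutoxy-2,3,3-trimethylcyclohexa-1,5-dien-1-yl) carbonate, via lithium dienolate 5 (not isolated)
Conditions: LiN(i-Pr)2, TMEDA, THF, −78 °C; ClCO2CH2CH=CH2, −78 °C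
Reagents that add atoms: allyl chloroformate, C=CCOC(Cl)=O
Why: A second alpha' deprotonation gives the fully substituted dienolate, which the hard chloroformate acylates on oxygen (favoured by TMEDA and the hindered carbon terminus) to give the enol carbonate needed for decarboxylative allylation.

Step 4
Reactants: 6 allyl (5-isobutoxy-2,3,3-trimethylcyclohexa-1,5-dien-1-yl) carbonate
Product: 7 (R)-6-allyl-3-isobutoxy-5,5,6-trimethylcyclohex-2-en-1-one
Conditions: Pd2(dba)3 (2.5 mol %), (S)-(CF3)3-t-Bu-PHOX (6 mol %), toluene, 30 °C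
Reagents that add atoms: none
Why: Decarboxylative asymmetric allylic alkylation (Tsuji allylation): oxidative addition of zerovalent palladium and loss of CO2 give an allylpalladium enolate that forms the C–C bond inside the chiral PHOX pocket, which sets the quaternary carbon as (R); the electron-poor ligand is chosen for this hindered vinylogous-ester enolate flanked by a gem-dimethyl carbon.

Step 5
Reactants: 7 (R)-6-allyl-3-isobutoxy-5,5,6-trimethylcyclohex-2-en-1-one
Product: 8 (R)-3-isobutoxy-5,5,6-trimethyl-6-[(E)-prop-1-en-1-yl]cyclohex-2-en-1-one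
Conditions: RuHCl(CO)(PPh3)3 (5 mol %), toluene, 80 °C
Reagents that add atoms: none
Why: Ruthenium hydride-catalysed alkene isomerisation (hydrometalation/beta-hydride elimination) moves the terminal double bond one position to the preferred (E)-propenyl group and must stop there because the neighbouring carbon is quaternary.

Step 6
Reactants: 8 (R)-3-isobutoxy-5,5,6-trimethyl-6-[(E)-prop-1-en-1-yl]cyclohex-2-en-1-one
Product: 9 (6S)-6-(1,2-dihydroxypropyl)-3-isobutoxy-5,5,6-trimethylcyclohex-2-en-1-one (syn-diol, both facial isomers)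
Conditions: OsO4 (2 mol %), NMO, acetone/H2O, rt
Reagents that add atoms: osmium tetroxide (oxygen carrier), O=[Os](=O)(=O)=O; N-methylmorpholine N-oxide (terminal oxygen source), C[N+]1([O-])CCOCC1; water, O
Why: Catalytic OsO4/NMO syn-dihydroxylation takes the isolated propenyl double bond in preference to the deactivated vinylogous-ester C=C; the two carbinol centres form as a mixture, which is inconsequential because one is oxidised in step 8 and the other planarised in step 10.

Step 7
Reactants: 9 (6S)-6-(1,2-dihydroxypropyl)-3-isobutoxy-5,5,6-trimethylcyclohex-2-en-1-one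
Product: 10 (6S)-6-[1-hydroxy-2-(methoxymethoxy)propyl]-3-isobutoxy-5,5,6-trimethylcyclohex-2-en-1-one
Conditions: MOMCl (1.1 equiv), i-Pr2NEt, CH2Cl2, 0 °C
Reagents that add atoms: chloromethyl methyl ether, COCCl
Why: Alkoxymethylation goes to the less hindered methyl-bearing carbinol, since the other hydroxyl is neopentylic beside the quaternary carbon; this installs the O–CH2 unit that becomes the oxolane CH2.

Step 8
Reactants: 10 (6S)-6-[1-hydroxy-2-(methoxymethoxy)propyl]-3-isobutoxy-5,5,6-trimethylcyclohex-2-en-1-one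
Product: 11 (6R)-3-isobutoxy-6-[2-(methoxymethoxy)propanoyl]-5,5,6-trimethylcyclohex-2-en-1-one (epimers at the alkoxy carbon)
Conditions: Dess–Martin periodinane, NaHCO3, CH2Cl2, rt
Reagents that add atoms: none
Why: Dess–Martin oxidation converts the hindered secondary alcohol into the ketone under buffered, non-basic conditions that avoid retro-aldol cleavage of the beta-hydroxy ketone and leave the MOM acetal intact.

Step 9
Reactants: 11 (6R)-3-isobutoxy-6-[2-(methoxymethoxy)propanoyl]-5,5,6-trimethylcyclohex-2-en-1-one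
Product: 12 (4R)-4-[2-(methoxymethoxy)propanoyl]-4,5,5-trimethylcyclohexane-1,3-dione
Conditions: 1 M HCl, THF, rt
Reagents that add atoms: water, O
Why: Dilute aqueous acid hydrolyses the vinylogous ester (C-protonation, addition of water) to the 1,3-dione while the MOM acetal, which needs stronger acid, should survive; the quaternary stereocentre is not enolisable.

Step 10
Reactants: 12 (4R)-4-[2-(methoxymethoxy)propanoyl]-4,5,5-trimethylcyclohexane-1,3-dione
Product: 13 (6R)-6-[(E)-2-(methoxymethoxy)-1-(triethylsilyloxy)prop-1-en-1-yl]-5,5,6-trimethyl-1,3-bis(triethylsilyloxy)cyclohexa-1,3-diene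
Conditions: Et3SiOTf (3.6 equiv), Et3N, CH2Cl2, −78 → 0 °C; non-aqueous work-up, used crude
Reagents that add atoms: triethylsilyl trifluoromethanesulfonate, CC[Si](CC)(CC)OS(=O)(=O)C(F)(F)F
Why: Soft enolisation with silyl triflate and amine silylates all three carbonyls; the quaternary ring carbon allows only the 1,3-bis(silyloxy)-1,3-diene, and the side-chain enol silane is expected mainly as the (E)-isomer, in which the small alkoxy group rather than methyl lies cis to the quaternary carbon.

Step 11
Reactants: 13 (6R)-6-[(E)-2-(methoxymethoxy)-1-(triethylsilyloxy)prop-1-en-1-yl]-5,5,6-trimethyl-1,3-bis(triethylsilyloxy)cyclohexa-1,3-diene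
Product: 17 (1R,3S,6R,7S)-1,3,10,10-tetramethyl-7-(triethylsilyloxy)-4-oxatricyclo[4.3.1.0(3,7)]decane-2,9-dione, via oxocarbenium triflate 14 (not isolated), via bis(silyloxy)allyl cation 15 (not isolated), via cage enol silane 16 (not isolated)
Conditions: Et3SiOTf (20 mol %), 2,6-di-tert-butyl-4-methylpyridine (30 mol %), CH2Cl2 (0.005 M), −78 → −20 °C; then 0.5 M HCl, THF, 0 °C
Reagents that add atoms: none
Why: Proposed new method: catalytic Et3SiOTf ionises the MOM acetal (MeOSiEt3 leaves) to oxocarbenium 14, an O-silylated acyl-stabilised carbonyl ylide CH2=O(+)–C(CH3)=C(OSiEt3), whose CH2 is attacked by the terminal carbon of the bis(silyloxy)diene to give allyl cation 15, which is then captured at its oxygenated terminus by the side-chain enol silane with release of Et3SiOTf, a net formal (3+2) cycloaddition of a carbonyl ylide to an enol ether. The closest known reactions are the Lewis-acid-mediated addition of silyl enol ethers to MOM- or MEM-derived alkoxymethyl cations (Mukaiyama-type Prins cyclisation), the terminal-carbon reactivity of 1,3-bis(silyloxy)-1,3-dienes, the intramolecular Mukaiyama aldol, and oxidopyrylium-type carbonyl ylide cycloadditions. The first closure forms a seven-membered ring, endo-trig at the oxocarbenium and exo at the diene; the second is a 6-(enolendo)-exo-trig aldol that completes the bicyclo[2.2.2]octane and the five-membered ether together. The three new stereocentres (ring CH, O–C(CH3), silyloxy bridgehead) are dictated by the existing quaternary carbon, because the tether delivers CH2 only to the diene face bearing the side chain and the short O–CH2 bridge enforces cis fusion, so a single cage should result. The step needs attack at the terminal rather than the central diene carbon (favoured by the vinylogous preference and the delocalised cation, and only this adduct can close further), reaction of the ene-diol unit through the carbon beta to silyloxy (secured by enol-silane polarisation and irreversible silyl loss), and the (E)-enol silane, which holds CH2=O(+) cis to the ring. High dilution and the hindered pyridine suppress intermolecular capture and protodesilylation, and the acidic quench hydrolyses only the enol silane of 16.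

Step 12
Reactants: 18 ethyl (S)-3-hydroxy-3-phenylpropanoate
Product: 19 (S)-3-hydroxy-N-methoxy-N-methyl-3-phenylpropanamide
Conditions: MeNH(OMe)·HCl, i-PrMgCl, THF, −20 → 0 °C
Reagents that add atoms: N,O-dimethylhydroxylamine hydrochloride, CNOC.Cl
Why: Aminolysis of the ester by the chloromagnesium amide of N,O-dimethylhydroxylamine gives the N-methoxy-N-methylamide; the purchased (S)-carbinol stereocentre is not involved.

Step 13
Reactants: 19 (S)-3-hydroxy-N-methoxy-N-methyl-3-phenylpropanamide
Product: 20 (S)-N-methoxy-N-methyl-3-phenyl-3-(triethylsilyloxy)propanamide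
Conditions: Et3SiCl, imidazole, DMF, 0 °C → rt
Reagents that add atoms: chlorotriethylsilane, CC[Si](Cl)(CC)CC
Why: Standard silylation protects the benzylic hydroxyl for the enolate acylation; configuration unchanged.

Step 14
Reactants: 17 (1R,3S,6R,7S)-1,3,10,10-tetramethyl-7-(triethylsilyloxy)-4-oxatricyclo[4.3.1.0(3,7)]decane-2,9-dione; 20 (S)-N-methoxy-N-methyl-3-phenyl-3-(triethylsilyloxy)propanamide
Product: 22 (1R,3S,6R,7R)-9-hydroxy-1,3,10,10-tetramethyl-8-[(S)-3-phenyl-3-(triethylsilyloxy)propanoyl]-7-(triethylsilyloxy)-4-oxatricyclo[4.3.1.0(3,7)]dec-8-en-2-one (enol form of the 1,3-diketone), via lithium enolate 21 (not isolated)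
Conditions: LiN(SiMe3)2 (1.1 equiv), THF, −78 °C; then 20, −78 → 0 °C; aq. NH4Cl
Reagents that add atoms: none
Why: Crossed Claisen-type C-acylation: the C9 ketone can enolise only toward C8 (the C2 ketone has two quaternary neighbours), and the lithium enolate adds to the amide to give a chelated tetrahedral intermediate that releases the 1,3-diketone on work-up; no stereocentre is formed, and the enantiopure side chain turns any residual cage enantiomer into a separable diastereomer.

Step 15
Reactants: 22 (1R,3S,6R,7R)-9-hydroxy-1,3,10,10-tetramethyl-8-[(S)-3-phenyl-3-(triethylsilyloxy)propanoyl]-7-(triethylsilyloxy)-4-oxatricyclo[4.3.1.0(3,7)]dec-8-en-2-one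
Product: 24 target CNP0322161.1, via hydroxy diketone 23 (not isolated)
Conditions: HF·pyridine, MeCN, 0 °C → rt; then TsOH·H2O (cat.), CH2Cl2, 4 Å MS, rt
Reagents that add atoms: none
Why: Both silyl ethers are removed and the freed benzylic hydroxyl adds to the enolised C9 carbonyl (6-exo-trig hemiketalisation) followed by acid-catalysed dehydration to the 2,3-dihydropyran-4-one; the benzylic C–O bond is never broken, so (S) is retained, and the tertiary alcohol is unmasked only under non-basic conditions, which avoids retro-aldol opening of the cage.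

**Compound list**

1 | dimedone (5,5-dimethylcyclohexane-1,3-dione) | CC1(C)CC(=O)CC(=O)C1 | starting material
2 | 3-isobutoxy-5,5-dimethylcyclohex-2-en-1-one | CC(C)COC1=CC(=O)CC(C)(C)C1 | intermediate
3 | lithium dienolate of 2 (alpha' enolate) | [Li+].[O-]C1=CC(C)(C)CC(OCC(C)C)=C1 | intermediate (not isolated)
4 | rac-3-isobutoxy-5,5,6-trimethylcyclohex-2-en-1-one | CC(C)COC1=CC(=O)C(C)C(C)(C)C1 | intermediate
5 | lithium dienolate of 4 (tetrasubstituted alpha' enolate) | [Li+].[O-]C1=C(C)C(C)(C)CC(OCC(C)C)=C1 | intermediate (not isolated)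
6 | allyl (5-isobutoxy-2,3,3-trimethylcyclohexa-1,5-dien-1-yl) carbonate | C=CCOC(=O)OC1=C(C)C(C)(C)CC(OCC(C)C)=C1 | intermediate
7 | (R)-6-allyl-3-isobutoxy-5,5,6-trimethylcyclohex-2-en-1-one | C=CC[C@@]1(C)C(=O)C=C(OCC(C)C)CC1(C)C | intermediate
8 | (R)-3-isobutoxy-5,5,6-trimethyl-6-[(E)-prop-1-en-1-yl]cyclohex-2-en-1-one | C/C=C/[C@@]1(C)C(=O)C=C(OCC(C)C)CC1(C)C | intermediate
9 | (6S)-6-(1,2-dihydroxypropyl)-3-isobutoxy-5,5,6-trimethylcyclohex-2-en-1-one (syn-diol, carbinol centres as a mixture) | CC(O)C(O)[C@@]1(C)C(=O)C=C(OCC(C)C)CC1(C)C | intermediate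
10 | (6S)-6-[1-hydroxy-2-(methoxymethoxy)propyl]-3-isobutoxy-5,5,6-trimethylcyclohex-2-en-1-one (side-chain centres as a mixture) | COCOC(C)C(O)[C@@]1(C)C(=O)C=C(OCC(C)C)CC1(C)C | intermediate
11 | (6R)-3-isobutoxy-6-[2-(methoxymethoxy)propanoyl]-5,5,6-trimethylcyclohex-2-en-1-one (epimers at the alkoxy carbon) | COCOC(C)C(=O)[C@@]1(C)C(=O)C=C(OCC(C)C)CC1(C)C | intermediate
12 | (4R)-4-[2-(methoxymethoxy)propanoyl]-4,5,5-trimethylcyclohexane-1,3-dione (epimers at the alkoxy carbon) | COCOC(C)C(=O)[C@@]1(C)C(=O)CC(=O)CC1(C)C | intermediate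
13 | (6R)-6-[(E)-2-(methoxymethoxy)-1-(triethylsilyloxy)prop-1-en-1-yl]-5,5,6-trimethyl-1,3-bis(triethylsilyloxy)cyclohexa-1,3-diene | COCO/C(C)=C(O[Si](CC)(CC)CC)\[C@@]1(C)C(O[Si](CC)(CC)CC)=CC(O[Si](CC)(CC)CC)=CC1(C)C | intermediate
14 | {(E)-1-[(1R)-1,6,6-trimethyl-2,4-bis(triethylsilyloxy)cyclohexa-2,4-dien-1-yl]-1-(triethylsilyloxy)prop-1-en-2-yl}(methylidene)oxonium triflate | C=[O+]/C(C)=C(O[Si](CC)(CC)CC)\[C@@]1(C)C(O[Si](CC)(CC)CC)=CC(O[Si](CC)(CC)CC)=CC1(C)C.[O-]S(=O)(=O)C(F)(F)F | intermediate (not isolated)
15 | [(1R,6R)-4,6,10,10-tetramethyl-5,7-bis(triethylsilyloxy)-3-oxabicyclo[4.3.1]deca-4,7-dien-9-ylidene](triethylsilyl)oxonium triflate (delocalised 1,3-bis(silyloxy)allyl cation) | CC1(C)[C@@H]2COC(C)=C(O[Si](CC)(CC)CC)[C@@]1(C)C(O[Si](CC)(CC)CC)=CC2=[O+][Si](CC)(CC)CC.[O-]S(=O)(=O)C(F)(F)F | intermediate (not isolated)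
16 | (1R,3S,6R,7R)-1,3,10,10-tetramethyl-7,9-bis(triethylsilyloxy)-4-oxatricyclo[4.3.1.0(3,7)]dec-8-en-2-one | CC1(C)[C@@H]2CO[C@]3(C)C(=O)[C@@]1(C)C(O[Si](CC)(CC)CC)=C[C@]23O[Si](CC)(CC)CC | intermediate (not isolated)
17 | (1R,3S,6R,7S)-1,3,10,10-tetramethyl-7-(triethylsilyloxy)-4-oxatricyclo[4.3.1.0(3,7)]decane-2,9-dione | CC1(C)[C@@H]2CO[C@]3(C)C(=O)[C@@]1(C)C(=O)C[C@]23O[Si](CC)(CC)CC | intermediate
18 | ethyl (S)-3-hydroxy-3-phenylpropanoate | CCOC(=O)C[C@H](O)c1ccccc1 | starting material
19 | (S)-3-hydroxy-N-methoxy-N-methyl-3-phenylpropanamide | CON(C)C(=O)C[C@H](O)c1ccccc1 | intermediate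
20 | (S)-N-methoxy-N-methyl-3-phenyl-3-(triethylsilyloxy)propanamide | CON(C)C(=O)C[C@H](O[Si](CC)(CC)CC)c1ccccc1 | intermediate
21 | lithium C8–C9 enolate of 17 | [Li+].CC1(C)[C@@H]2CO[C@]3(C)C(=O)[C@@]1(C)C([O-])=C[C@]23O[Si](CC)(CC)CC | intermediate (not isolated)
22 | (1R,3S,6R,7R)-9-hydroxy-1,3,10,10-tetramethyl-8-[(S)-3-phenyl-3-(triethylsilyloxy)propanoyl]-7-(triethylsilyloxy)-4-oxatricyclo[4.3.1.0(3,7)]dec-8-en-2-one | CC1(C)[C@@H]2CO[C@]3(C)C(=O)[C@@]1(C)C(O)=C(C(=O)C[C@H](O[Si](CC)(CC)CC)c1ccccc1)[C@]23O[Si](CC)(CC)CC | intermediate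
23 | (1R,3S,6R,7R)-7,9-dihydroxy-8-[(S)-3-hydroxy-3-phenylpropanoyl]-1,3,10,10-tetramethyl-4-oxatricyclo[4.3.1.0(3,7)]dec-8-en-2-one | CC1(C)[C@@H]2CO[C@]3(C)C(=O)[C@@]1(C)C(O)=C(C(=O)C[C@H](O)c1ccccc1)[C@]23O | intermediate (not isolated)
24 | target CNP0322161.1: (S)-2-phenyl-2,3-dihydropyran-4-one fused through its C5=C6 bond to C8=C9 of the (1R,3S,6R,7R)-7-hydroxy-1,3,10,10-tetramethyl-4-oxatricyclo[4.3.1.0(3,7)]dec-8-en-2-one cage (ring oxygen on C9) | CC1(C)[C@@H]2CO[C@]3(C)C(=O)[C@@]1(C)C1=C(C(=O)C[C@@H](c4ccccc4)O1)[C@]23O | target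

**Totals.** 15 steps in all; longest linear sequence 13 steps (steps 1–11, 14, 15).

**Steps most likely to fail**

1. Step 11 (proposed new method). The oxocarbenium may be captured at the central diene carbon, by a silyloxy oxygen, or intermolecularly, or the enol silanes may be protodesilylated before the second ring closes. The fallback separates the two closures into known reactions; it sets out from 12 and comes back at 16. Only the ring carbonyls of 12 are silylated (Et3SiOTf 2.1 equiv, Et3N, −78 °C) to give the bis(silyloxy)diene ketone F1. An intramolecular Mukaiyama-type alkoxymethylation (BF3·OEt2 or catalytic Et3SiOTf) then forms only the CH2–CH bond and gives the isolable oxa-bridged enone F2. Its side-chain ketone is enolised separately (Et3SiOTf, Et3N) and closed by an intramolecular Mukaiyama aldol (TiCl4 or catalytic Et3SiOTf) to 16, which is hydrolysed to 17 as in step 11.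

2. Step 4. Enantiofacial discrimination may be insufficient in the allyl transfer to the hindered enolate beside the gem-dimethyl carbon, or the enolate may be protonated prematurely. The fallback sets out from 4 and comes back at 7: direct allylation of the lithium dienolate of 4 with allyl bromide gives racemic allyl ketone F3, which is resolved by preparative chromatography on a chiral stationary phase; the (R)-enantiomer is 7.

3. Step 14. Acyl transfer to the hindered bicyclic enolate may be slow, with competing proton transfer and beta-elimination of silanolate from the amide. The fallback sets out from 20 and comes back at 22: i-Bu2AlH reduction of 20 gives (S)-3-phenyl-3-(triethylsilyloxy)propanal F4; aldol addition of lithium enolate 21 to this more reactive electrophile gives beta-hydroxy ketone F5 (epimers at C8 and the carbinol are inconsequential); Dess–Martin oxidation gives 22.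

**Further compounds**

F1 | step 11 | (6R)-6-[2-(methoxymethoxy)propanoyl]-5,5,6-trimethyl-1,3-bis(triethylsilyloxy)cyclohexa-1,3-diene | COCOC(C)C(=O)[C@@]1(C)C(O[Si](CC)(CC)CC)=CC(O[Si](CC)(CC)CC)=CC1(C)C
F2 | step 11 | (1R,6R)-4,6,10,10-tetramethyl-7-(triethylsilyloxy)-3-oxabicyclo[4.3.1]dec-7-ene-5,9-dione (C4 epimers) | CC1(C)[C@@H]2COC(C)C(=O)[C@@]1(C)C(O[Si](CC)(CC)CC)=CC2=O
F3 | step 4 | rac-6-allyl-3-isobutoxy-5,5,6-trimethylcyclohex-2-en-1-one | C=CCC1(C)C(=O)C=C(OCC(C)C)CC1(C)C
F4 | step 14 | (S)-3-phenyl-3-(triethylsilyloxy)propanal | O=CC[C@H](O[Si](CC)(CC)CC)c1ccccc1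
F5 | step 14 | 8-[1-hydroxy-(3S)-3-phenyl-3-(triethylsilyloxy)propyl] derivative of 17 (cage configured as in 17; C8 and carbinol epimers) | CC1(C)[C@@H]2CO[C@]3(C)C(=O)[C@@]1(C)C(=O)C(C(O)C[C@H](O[Si](CC)(CC)CC)c1ccccc1)[C@]23O[Si](CC)(CC)CC
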